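**Retrosynthetic overview** (hydroazulene numbering: C1 CH–OAc, C2 CH2, C3 C(OH)iPr, C3a, C4 CH–O-aroyl, C5=C6(Me), C7 C=O, C8 CH2, C8a C–Me)
- Late stage: acetate and aryl ester adjustments; the C7 enone comes from an intramolecular Nozaki–Hiyama–Kishi closure of C6–C7 (seven-membered ring, formed second) followed by oxidation.
- The C3 carbinol comes from isopropyl addition to a cyclopentanone; C3a–C4 comes from an aldol of the enolate released when the C8a methyl is added by cuprate trans to the C1 silyloxy group.
- The cyclopentenone (C3 ketone, C3a=C8a enone, C1 carbinol, C2 methylene) comes in one operation from a flat furan: Piancatelli rearrangement of (4-allylfuran-2-yl)methanol, whose 4π electrocyclization makes the C1–C2 bond and closes the five-membered ring first.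
- Enabling feature: in the five-membered ring the oxygen-bearing C1 and C3 flank the C2 methylene, and C3 is bonded to the ring-fusion pair C3a/C8a; the ring is therefore a masked 4-hydroxycyclopent-2-enone, the direct product of a 2-furylmethanol and water.
- Absolute configuration: lipase resolution of the C1 carbinol, which then relays to C8a, C3a, C4 and C3.

Key step: step 3

Remark: the lipase is taken to prefer the (4R)-alcohol, the sense it shows with 4-hydroxycyclopent-2-enone and allethrolone-type cyclopentenolones; with the opposite sense the unreacted alcohol of step 4 would be silylated directly.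

Step 1
Reactants: 1 4-bromofuran-2-carbaldehyde; 2 allyltributylstannane
Product: 3 4-(prop-2-en-1-yl)furan-2-carbaldehyde
Conditions: Pd(PPh3)4 (5 mol %), toluene, 100 °C
Reagents that add atoms: allyltributylstannane (2), C=CC[Sn](CCCC)(CCCC)CCCC
Why: Stille coupling, in which zerovalent palladium should insert into the C4–Br bond (activated by the 2-formyl group) and take the allyl group from tin while the aldehyde stays untouched; no stereocentre is formed.

Step 2
Reactants: 3 4-(prop-2-en-1-yl)furan-2-carbaldehyde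
Product: 4 [4-(prop-2-en-1-yl)furan-2-yl]methanol
Conditions: NaBH4, MeOH, 0 °C
Reagents that add atoms: none
Why: Borohydride 1,2-reduction of the aldehyde, which should leave the furan and the terminal alkene alone; no stereocentre is formed.

Step 3
Reactants: 4 [4-(prop-2-en-1-yl)furan-2-yl]methanol
Product: 5 rac-4-hydroxy-3-(prop-2-en-1-yl)cyclopent-2-en-1-one
Conditions: H2O (0.05 M), KH2PO4/H3PO4 buffer pH 4, sealed vessel, microwave, 200 °C, 5–15 min
Reagents that add atoms: water, O
Why: Piancatelli rearrangement: acid-assisted ionisation of the primary furfuryl alcohol gives the 2-furfuryl cation, water adds at the free C5 of the furan, the 5-hydroxy-2-methylene-2,5-dihydrofuran opens to a 1,4-dihydroxypentadienyl cation, and a thermal conrotatory 4π electrocyclisation joins the former CH2OH carbon (later C2) to the former furan C5 (later C1) before proton loss gives the enone. The closest known reactions are the rearrangements of furfuryl alcohol itself and of 5-methylfurfuryl alcohol to 4-hydroxycyclopent-2-enones in hot water. The five-membered ring closes by Nazarov-type 4π electrocyclisation of a pentadienyl cation, which dearomatises the furan and turns its oxygen into the C3 carbonyl. The single new stereocentre (the carbinol carbon, later C1) has no controlling element, so 5 is expected racemic and is resolved in steps 4 and 5. The step needs water to attack C5 and cyclisation to outrun polymerisation of the furfuryl cation: C5 is the only unsubstituted α-position, the 4-allyl group stabilises the oxyallyl cation formed on ring closure, and high dilution, pH 4 and a short time at high temperature keep the cation concentration low while the isolated terminal alkene is not protonated.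

Step 4
Reactants: 5 rac-4-hydroxy-3-(prop-2-en-1-yl)cyclopent-2-en-1-one
Product: 6 (1R)-4-oxo-2-(prop-2-en-1-yl)cyclopent-2-en-1-yl acetate
Conditions: Burkholderia cepacia lipase (Amano lipase PS), vinyl acetate, MTBE, 30 °C, stopped near half conversion
Reagents that add atoms: vinyl acetate, CC(=O)OC=C
Why: Lipase-catalysed irreversible transesterification (kinetic resolution), in which the enzyme should acetylate the (4R)-alcohol much faster than its enantiomer, so that the (R)-acetate can be separated from unreacted (S)-5; the stereocentre made in step 3 is sorted, not created.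

Step 5
Reactants: 6 (1R)-4-oxo-2-(prop-2-en-1-yl)cyclopent-2-en-1-yl acetate
Product: 7 (4R)-4-hydroxy-3-(prop-2-en-1-yl)cyclopent-2-en-1-one
Conditions: Burkholderia cepacia lipase (Amano lipase PS), phosphate buffer pH 7, acetone, rt
Reagents that add atoms: none
Why: Lipase-catalysed ester hydrolysis with the same enantiopreference, which should free the (R)-alcohol at neutral pH (no base that could eliminate the β-acyloxy ketone) and raise its enantiomeric purity a second time.

Step 6
Reactants: 7 (4R)-4-hydroxy-3-(prop-2-en-1-yl)cyclopent-2-en-1-one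
Product: 8 (4R)-4-[(tert-butyldimethylsilyl)oxy]-3-(prop-2-en-1-yl)cyclopent-2-en-1-one
Conditions: TBSCl, imidazole, DMF, rt
Reagents that add atoms: tert-butyldimethylsilyl chloride, CC(C)(C)[Si](C)(C)Cl
Why: Silylation of the secondary alcohol under mild base, giving the bulky ether that later steers the cuprate and survives the organometallic steps; the stereocentre is untouched.

Step 7
Reactants: 9 but-2-yn-1-ol
Product: 11 (2Z)-3-iodobut-2-en-1-ol, via cyclic alkenylalanate 10 (not isolated)
Conditions: NaAlH2(OCH2CH2OMe)2, THF, 0 °C to rt; then I2, THF, −78 to 0 °C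
Reagents that add atoms: iodine, II
Why: Alkoxide-directed trans-hydroalumination of the propargylic alcohol places aluminium on C3 cis to the CH2O group in a five-membered alanate, and iodinolysis with retention should give the Z-iodoalkene.

Step 8
Reactants: 11 (2Z)-3-iodobut-2-en-1-ol
Product: 12 (2Z)-3-iodobut-2-enal
Conditions: MnO2, CH2Cl2, rt, dark; solution used at once
Reagents that add atoms: none
Why: Allylic oxidation on neutral MnO2, which should not isomerise the Z-alkene if the aldehyde is used immediately.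

Step 9
Reactants: 8 (4R)-4-[(tert-butyldimethylsilyl)oxy]-3-(prop-2-en-1-yl)cyclopent-2-en-1-one; 12 (2Z)-3-iodobut-2-enal
Product: 14 (2R,3S,4R)-4-[(tert-butyldimethylsilyl)oxy]-2-[(1S,2Z)-1-hydroxy-3-iodobut-2-en-1-yl]-3-methyl-3-(prop-2-en-1-yl)cyclopentan-1-one, via lithium enolate 13 (not isolated)
Conditions: Me2CuLi (from MeLi and CuI), Et2O, −78 to −40 °C; then 12, THF, −78 °C; aq. NH4Cl
Reagents that add atoms: lithium dimethylcuprate, [Li+].C[Cu-]C; (2Z)-3-iodobut-2-enal (12), C/C(I)=C/C=O
Why: Conjugate addition–aldol sequence: the cuprate should deliver methyl to the β-carbon on the face opposite the adjacent silyloxy group (quaternary carbon, later C8a, methyl trans to oxygen), and the regiodefined enolate 13 should add 1,2 to the β-iodoenal through a closed chair transition state on the face of that new methyl, away from the allyl and silyloxy groups, which places the side chain trans to the allyl group (later C3a) and gives the anti aldol (later C4).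

Step 10
Reactants: 14 (the aldol of step 9)
Product: 15 (1S,2R,3S,4R)-4-[(tert-butyldimethylsilyl)oxy]-2-[(1S,2Z)-1-hydroxy-3-iodobut-2-en-1-yl]-3-methyl-1-(propan-2-yl)-3-(prop-2-en-1-yl)cyclopentan-1-ol
Conditions: iPrMgCl (3 equiv), CeCl3 (anhydrous, 3 equiv), THF, −78 °C; aq. NH4Cl
Reagents that add atoms: isopropylmagnesium chloride, CC(C)[Mg]Cl
Why: Organocerium 1,2-addition: the weakly basic isopropylcerium reagent should add to the hindered ketone without enolisation, retro-aldol cleavage, β-elimination of the silyloxy group or iodine–metal exchange (the first equivalent is used up by the free hydroxyl), attacking the face opposite the α-side chain so that the new tertiary hydroxyl (later C3) is cis to that chain and trans to the silyloxy group.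

Step 11
Reactants: 15 (the diol of step 10); 16 4-(acetyloxy)benzoyl chloride
Product: 17 (1S,2Z)-1-[(1R,2S,4R,5S)-4-[(tert-butyldimethylsilyl)oxy]-2-hydroxy-5-methyl-2-(propan-2-yl)-5-(prop-2-en-1-yl)cyclopentyl]-3-iodobut-2-en-1-yl 4-(acetyloxy)benzoate
Conditions: pyridine, DMAP (cat.), CH2Cl2, 0 °C to rt
Reagents that add atoms: 4-(acetyloxy)benzoyl chloride (16), CC(=O)Oc1ccc(cc1)C(Cl)=O
Why: Acylation of the secondary allylic alcohol with an acid chloride under nucleophilic catalysis; the tertiary isopropyl carbinol is too hindered to react and the carbinol configuration is retained.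

Step 12
Reactants: 17 (the ester of step 11)
Product: 19 (1S,2Z)-1-[(1R,2S,4R,5S)-4-[(tert-butyldimethylsilyl)oxy]-2-hydroxy-5-methyl-5-(2-oxoethyl)-2-(propan-2-yl)cyclopentyl]-3-iodobut-2-en-1-yl 4-(acetyloxy)benzoate, via vicinal diol 18 (not isolated)
Conditions: OsO4 (2 mol %), NaIO4 (4 equiv), 2,6-lutidine, dioxane/H2O 3:1, rt
Reagents that add atoms: sodium periodate, [Na+].[O-]I(=O)(=O)=O, as stoichiometric oxygen source, delivered through osmium tetroxide, O=[Os](=O)(=O)=O
Why: Lemieux–Johnson oxidation, in which osmylation should pick the unhindered monosubstituted alkene over the trisubstituted, iodine-bearing alkene next to the ester, and periodate cleaves the diol to the aldehyde; the trans disposition of the tertiary hydroxyl and the new aldehyde arm prevents lactol formation.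

Step 13
Reactants: 19 (the aldehyde of step 12)
Product: 20 (1R,3S,3aR,4R,8aS)-1-[(tert-butyldimethylsilyl)oxy]-3,7-dihydroxy-6,8a-dimethyl-3-(propan-2-yl)-1,2,3,3a,4,7,8,8a-octahydroazulen-4-yl 4-(acetyloxy)benzoate (both C7 epimers)
Conditions: CrCl2 (8 equiv), NiCl2 (2 mol %), degassed DMSO, 0.005 M, rt
Reagents that add atoms: none
Why: Intramolecular Nozaki–Hiyama–Kishi reaction: zerovalent nickel should insert into the alkenyl C–I bond with retention of the Z geometry and the alkenylchromium species formed by transmetalation should add only to the aldehyde (esters, silyl ether and tertiary alcohol tolerated), closing the seven-membered ring trans-fused because the two arms sit trans on the cyclopentane; the new C7 carbinol is not controlled and is removed in step 14.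

Step 14
Reactants: 20 (the allylic alcohol of step 13)
Product: 21 (1R,3S,3aR,4R,8aS)-1-[(tert-butyldimethylsilyl)oxy]-3-hydroxy-6,8a-dimethyl-7-oxo-3-(propan-2-yl)-1,2,3,3a,4,7,8,8a-octahydroazulen-4-yl 4-(acetyloxy)benzoate
Conditions: Dess–Martin periodinane, NaHCO3, CH2Cl2, 0 °C to rt
Reagents that add atoms: none
Why: Dess–Martin oxidation of the only secondary alcohol, which should converge both C7 epimers on the enone and leave the tertiary alcohol untouched.

Step 15
Reactants: 21 (the enone of step 14)
Product: 22 (1R,3S,3aR,4R,8aS)-1,3-dihydroxy-6,8a-dimethyl-7-oxo-3-(propan-2-yl)-1,2,3,3a,4,7,8,8a-octahydroazulen-4-yl 4-(acetyloxy)benzoate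
Conditions: HF·pyridine, pyridine, THF, 0 °C to rt
Reagents that add atoms: none
Why: Fluoride-mediated desilylation under buffered, mildly acidic conditions, which should spare the aryl acetate, the allylic benzoate and the tertiary alcohol; C1 keeps its configuration.

Step 16
Reactants: 22 (the diol of step 15)
Product: 23 (1R,3S,3aR,4R,8aS)-1-(acetyloxy)-3-hydroxy-6,8a-dimethyl-7-oxo-3-(propan-2-yl)-1,2,3,3a,4,7,8,8a-octahydroazulen-4-yl 4-(acetyloxy)benzoate
Conditions: Ac2O, pyridine, DMAP (cat.), CH2Cl2, 0 °C
Reagents that add atoms: acetic anhydride, CC(=O)OC(C)=O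
Why: Acetylation of the secondary C1 alcohol, with the tertiary C3 alcohol expected to be too hindered to react under these conditions.

Step 17
Reactants: 23 (the bis-acetate of step 16)
Product: 24 (1R,3S,3aR,4R,8aS)-1-(acetyloxy)-3-hydroxy-6,8a-dimethyl-7-oxo-3-(propan-2-yl)-1,2,3,3a,4,7,8,8a-octahydroazulen-4-yl 4-hydroxybenzoate
Conditions: NH4OAc, MeOH/H2O 4:1, rt
Reagents that add atoms: none
Why: Chemoselective solvolysis of the aryl acetate, whose phenoxide leaving group makes it far more labile than the secondary alkyl acetate and the benzoate ester, should free the phenol and give the target.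

**Compound list**
1 | 4-bromofuran-2-carbaldehyde | O=Cc1cc(Br)co1 | starting material
2 | allyltributylstannane | C=CC[Sn](CCCC)(CCCC)CCCC | starting material
3 | 4-(prop-2-en-1-yl)furan-2-carbaldehyde | O=Cc1cc(CC=C)co1 | intermediate
4 | [4-(prop-2-en-1-yl)furan-2-yl]methanol | OCc1cc(CC=C)co1 | intermediate
5 | rac-4-hydroxy-3-(prop-2-en-1-yl)cyclopent-2-en-1-one | O=C1C=C(CC=C)C(O)C1 | intermediate
6 | (1R)-4-oxo-2-(prop-2-en-1-yl)cyclopent-2-en-1-yl acetate | O=C1C=C(CC=C)[C@H](OC(C)=O)C1 | intermediate
7 | (4R)-4-hydroxy-3-(prop-2-en-1-yl)cyclopent-2-en-1-one | O=C1C=C(CC=C)[C@H](O)C1 | intermediate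
8 | (4R)-4-[(tert-butyldimethylsilyl)oxy]-3-(prop-2-en-1-yl)cyclopent-2-en-1-one | O=C1C=C(CC=C)[C@H](O[Si](C)(C)C(C)(C)C)C1 | intermediate
9 | but-2-yn-1-ol | CC#CCO | starting material
10 | sodium 2,2-bis(2-methoxyethoxy)-3-methyl-2,5-dihydro-1,2-oxaaluminol-2-uide (cyclic alkenylalanate) | [Na+].CC1=CCO[Al-]1(OCCOC)OCCOC | intermediate (not isolated)
11 | (2Z)-3-iodobut-2-en-1-ol | C/C(I)=C/CO | intermediate
12 | (2Z)-3-iodobut-2-enal | C/C(I)=C/C=O | intermediate
13 | lithium (3S,4R)-4-[(tert-butyldimethylsilyl)oxy]-3-methyl-3-(prop-2-en-1-yl)cyclopent-1-en-1-olate | CC(C)(C)[Si](C)(C)O[C@@H]1CC(O[Li])=C[C@]1(C)CC=C | intermediate (not isolated)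
14 | (2R,3S,4R)-4-[(tert-butyldimethylsilyl)oxy]-2-[(1S,2Z)-1-hydroxy-3-iodobut-2-en-1-yl]-3-methyl-3-(prop-2-en-1-yl)cyclopentan-1-one | CC(C)(C)[Si](C)(C)O[C@@H]1CC(=O)[C@@H]([C@H](O)/C=C(/C)I)[C@]1(C)CC=C | intermediate
15 | (1S,2R,3S,4R)-4-[(tert-butyldimethylsilyl)oxy]-2-[(1S,2Z)-1-hydroxy-3-iodobut-2-en-1-yl]-3-methyl-1-(propan-2-yl)-3-(prop-2-en-1-yl)cyclopentan-1-ol | CC(C)(C)[Si](C)(C)O[C@@H]1C[C@](O)(C(C)C)[C@@H]([C@H](O)/C=C(/C)I)[C@]1(C)CC=C | intermediate
16 | 4-(acetyloxy)benzoyl chloride | CC(=O)Oc1ccc(cc1)C(Cl)=O | starting material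
17 | (1S,2Z)-1-[(1R,2S,4R,5S)-4-[(tert-butyldimethylsilyl)oxy]-2-hydroxy-5-methyl-2-(propan-2-yl)-5-(prop-2-en-1-yl)cyclopentyl]-3-iodobut-2-en-1-yl 4-(acetyloxy)benzoate | CC(C)(C)[Si](C)(C)O[C@@H]1C[C@](O)(C(C)C)[C@@H]([C@H](OC(=O)c2ccc(OC(C)=O)cc2)/C=C(/C)I)[C@]1(C)CC=C | intermediate
18 | the 2,3-dihydroxypropyl analogue of 17 (vicinal diol, both carbinol epimers) | CC(C)(C)[Si](C)(C)O[C@@H]1C[C@](O)(C(C)C)[C@@H]([C@H](OC(=O)c2ccc(OC(C)=O)cc2)/C=C(/C)I)[C@]1(C)CC(O)CO | intermediate (not isolated)
19 | (1S,2Z)-1-[(1R,2S,4R,5S)-4-[(tert-butyldimethylsilyl)oxy]-2-hydroxy-5-methyl-5-(2-oxoethyl)-2-(propan-2-yl)cyclopentyl]-3-iodobut-2-en-1-yl 4-(acetyloxy)benzoate | CC(C)(C)[Si](C)(C)O[C@@H]1C[C@](O)(C(C)C)[C@@H]([C@H](OC(=O)c2ccc(OC(C)=O)cc2)/C=C(/C)I)[C@]1(C)CC=O | intermediate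
20 | (1R,3S,3aR,4R,8aS)-1-[(tert-butyldimethylsilyl)oxy]-3,7-dihydroxy-6,8a-dimethyl-3-(propan-2-yl)-1,2,3,3a,4,7,8,8a-octahydroazulen-4-yl 4-(acetyloxy)benzoate (C7 epimers) | CC(C)(C)[Si](C)(C)O[C@@H]1C[C@](O)(C(C)C)[C@H]2[C@H](OC(=O)c3ccc(OC(C)=O)cc3)C=C(C)C(O)C[C@]12C | intermediate
21 | (1R,3S,3aR,4R,8aS)-1-[(tert-butyldimethylsilyl)oxy]-3-hydroxy-6,8a-dimethyl-7-oxo-3-(propan-2-yl)-1,2,3,3a,4,7,8,8a-octahydroazulen-4-yl 4-(acetyloxy)benzoate | CC(C)(C)[Si](C)(C)O[C@@H]1C[C@](O)(C(C)C)[C@H]2[C@H](OC(=O)c3ccc(OC(C)=O)cc3)C=C(C)C(=O)C[C@]12C | intermediate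
22 | (1R,3S,3aR,4R,8aS)-1,3-dihydroxy-6,8a-dimethyl-7-oxo-3-(propan-2-yl)-1,2,3,3a,4,7,8,8a-octahydroazulen-4-yl 4-(acetyloxy)benzoate | O[C@@H]1C[C@](O)(C(C)C)[C@H]2[C@H](OC(=O)c3ccc(OC(C)=O)cc3)C=C(C)C(=O)C[C@]12C | intermediate
23 | (1R,3S,3aR,4R,8aS)-1-(acetyloxy)-3-hydroxy-6,8a-dimethyl-7-oxo-3-(propan-2-yl)-1,2,3,3a,4,7,8,8a-octahydroazulen-4-yl 4-(acetyloxy)benzoate | CC(=O)O[C@@H]1C[C@](O)(C(C)C)[C@H]2[C@H](OC(=O)c3ccc(OC(C)=O)cc3)C=C(C)C(=O)C[C@]12C | intermediate
24 | (1R,3S,3aR,4R,8aS)-1-(acetyloxy)-3-hydroxy-6,8a-dimethyl-7-oxo-3-(propan-2-yl)-1,2,3,3a,4,7,8,8a-octahydroazulen-4-yl 4-hydroxybenzoate | CC(=O)O[C@@H]1C[C@](O)(C(C)C)[C@H]2[C@H](OC(=O)c3ccc(O)cc3)C=C(C)C(=O)C[C@]12C | target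

**Step count**
Total: 17 steps. Longest linear sequence: 15 steps (steps 1–6 and 9–17; steps 7 and 8 make the aldehyde partner).

**Steps most likely to fail, with fallbacks**

Step 3. The primary furfuryl cation may polymerise faster than water adds, or the allyl group may migrate into conjugation at 200 °C. The fallback sets out from 3. Condensation with p-toluenesulfonyl hydrazide in MeOH would give tosylhydrazone F1. Reduction with catecholborane, then NaOAc·3H2O at reflux, would give 4-allyl-2-methylfuran F2. Oxidative ring opening of the furan with N-bromosuccinimide and NaHCO3 in aqueous acetone at −20 °C would give (2Z)-4-oxo-2-(prop-2-en-1-yl)pent-2-enal F3. Warming this cis-enedione in phosphate buffer (pH 7–8)/dioxane should close the same C1–C2 bond by intramolecular aldol addition of the methyl ketone to the aldehyde, and the route is rejoined at 5.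

Step 9. Anti/syn selectivity at the new carbinol carbon may be poor, and the cuprate may add slowly next to the silyloxy carbon. The fallback sets out from 8 and 12 and runs the same conjugate addition–aldol without regard to the carbinol configuration. The syn-aldol F4 (epimer of 14 at the carbinol carbon) is taken through the organocerium addition of step 10 to the epimeric diol F5. Mitsunobu esterification of F5 with 4-acetoxybenzoic acid (PPh3, diisopropyl azodicarboxylate, THF) inverts the carbinol carbon, so both aldol epimers converge, and the route is rejoined at 17.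

Step 13. The allylic ester may ionise or eliminate at the alkenylmetal stage, or intermolecular coupling may compete with seven-membered ring closure. The fallback sets out from 17. An intramolecular Heck reaction (Pd(OAc)2, PPh3, Ag2CO3, MeCN, 80 °C; 7-exo insertion of the alkenylpalladium into the allyl group, then β-hydride elimination) would give the bicyclic diene F6 with an exocyclic methylene at C7. Lemieux–Johnson cleavage of that methylene (OsO4 cat., NaIO4, 2,6-lutidine, dioxane/H2O) would give the enone, and the route is rejoined at 21.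

**Further compounds**
F1 | step 3 | N'-{(E)-[4-(prop-2-en-1-yl)furan-2-yl]methylidene}-4-methylbenzenesulfonohydrazide | Cc1ccc(cc1)S(=O)(=O)N/N=C/c1cc(CC=C)co1
F2 | step 3 | 2-methyl-4-(prop-2-en-1-yl)furan | Cc1cc(CC=C)co1
F3 | step 3 | (2Z)-4-oxo-2-(prop-2-en-1-yl)pent-2-enal | CC(=O)/C=C(CC=C)\C=O
F4 | step 9 | (2R,3S,4R)-4-[(tert-butyldimethylsilyl)oxy]-2-[(1R,2Z)-1-hydroxy-3-iodobut-2-en-1-yl]-3-methyl-3-(prop-2-en-1-yl)cyclopentan-1-one | CC(C)(C)[Si](C)(C)O[C@@H]1CC(=O)[C@@H]([C@@H](O)/C=C(/C)I)[C@]1(C)CC=C
F5 | step 9 | (1S,2R,3S,4R)-4-[(tert-butyldimethylsilyl)oxy]-2-[(1R,2Z)-1-hydroxy-3-iodobut-2-en-1-yl]-3-methyl-1-(propan-2-yl)-3-(prop-2-en-1-yl)cyclopentan-1-ol | CC(C)(C)[Si](C)(C)O[C@@H]1C[C@](O)(C(C)C)[C@@H]([C@@H](O)/C=C(/C)I)[C@]1(C)CC=C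
F6 | step 13 | (1R,3S,3aR,4R,8aS)-1-[(tert-butyldimethylsilyl)oxy]-3-hydroxy-6,8a-dimethyl-7-methylidene-3-(propan-2-yl)-1,2,3,3a,4,7,8,8a-octahydroazulen-4-yl 4-(acetyloxy)benzoate | CC(C)(C)[Si](C)(C)O[C@@H]1C[C@](O)(C(C)C)[C@H]2[C@H](OC(=O)c3ccc(OC(C)=O)cc3)C=C(C)C(=C)C[C@]12C
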